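## Structural features

Compound 15 is a diarylmethane: two identical benzene rings joined through one sp3 CH2 carbon, with no further ring and no stereocentre. The only stereocentres in the route are transient, namely the cis 3a/7a pairs of 13 and the bridgehead and ring-fusion centres of 10 to 12. Each ring carries five contiguous substituents: the bridge at C1, bromine at C2 and C3, hydroxyl at C4 and C5, and the only ring hydrogen at C6. The catechols are the fragile part, since they oxidise to o-quinones in air, above all as phenoxides. The aryl C–Br bonds do not tolerate hydrogenolytic, dissolving-metal or halogen–metal-exchange conditions late in a route. The real difficulty is regiochemical: two vicinal bromines must lie on the bridge side of each catechol while C6 stays free. In an electrophilic approach one bromine enters easily, but the second must go into a site flanked on both sides while the open C6, also ortho to oxygen, competes, and this must succeed completely on both rings. The key step uses the fact that the chain C6(H)–C1(CH2)–C2(Br)–C3(Br) is the carbon backbone of a 3-alkyl-4,5-dibromothiophene, which as its 1,1-dioxide is an electron-poor cyclic diene, while C4–C5 with their oxygens are a cis-enediol available as its cyclic carbonate; forming C3–C4 and C5–C6 by cycloaddition places every substituent by connectivity.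

## Logic of the disconnections

15 to 14. The two catechol units of 15 are traced back to the two cyclic carbonates of 14; four acyl C–O bonds are re-formed and no skeletal bond is cut. The carbonate is what the two-carbon partner of the key step brings with it, and it keeps the catechols inert to the oxidant of the preceding step. The gain is that the most oxidation-prone function appears only at the very end. The forward step must cleave two aryl carbonates without air oxidation of the product and without touching C–Br.

14 to 13. Each arene of 14 is traced back to a cis-3a,7a-dihydro ring by formal addition of H2 across C4–C5 (target numbering); again no skeletal bond is cut. This uncovers two cyclohexa-1,3-dienes with their sp3 carbons at the oxygenated positions, the retron of a cycloaddition–extrusion sequence. The price is four transient stereocentres that need no control beyond the cis fusion. The forward step must remove hydride from an oxygen-bearing allylic C–H faster than that carbon loses its carbonate oxygen.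

13 to 8 and 9. In each ring of 13 the bonds C3–C4 and C5–C6 are cut (four skeletal bonds in all) and C3 and C6 are re-joined through a sulfonyl bridge, giving 8 and two molecules of 9. The cut separates the halogenated, bridge-bearing four-carbon half from the dioxygenated two-carbon half. Two carbocycles are exchanged for five-membered heterocycles on which bromine and bridge can be placed by predictable heteroaromatic chemistry, and the symmetric two-carbon partner removes any regiochemical question. The forward step demands that cross-cycloaddition outruns self-addition of the sulfone rings and that the diene product survives. The free α-position of 8 cannot be blocked because it becomes C6–H, so 8 must be made cold, under neutral conditions, and used at once.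

8 to 7. The four S=O bonds are removed, giving 7, in which both heterocycles are aromatic. The reactive, non-aromatic diene is thus generated last from a stable precursor. The forward step needs an oxygen-transfer reagent strong enough for a bromine-deactivated thiophene but neutral and cold enough to spare the labile dioxide.

7 to 5. The two C–Br bonds at the α-carbons next to the existing bromines are cut, giving 5. These carbons carry the most acidic ring hydrogens (between sulfur and a C–Br carbon), so deprotonative metalation, not electrophilic substitution, fixes the regiochemistry. Each ring then needs only one bromine from its precursor. The forward step must metalate both rings there without touching the bridge CH2 and without halogen migration.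

5 to 4. The bridge CH2 is traced to a secondary carbinol (C–H to C–O) in 4. The oxygen is the handle left by a carbonyl-based assembly of the bridge. The forward step needs a reduction that spares aryl bromides, namely hydride capture of a stabilised diarylmethyl cation.

4 to 1 and 2. One aryl–carbinol C–C bond is cut, giving 1 (to be used as its β-lithio derivative) and 2, which already carries the second ring and the future bridge carbon at the aldehyde level. The cut joins two stock thiophenes in a single operation and makes every later step act on both halves of a symmetric molecule at once. The forward step needs a clean single bromine–lithium exchange on 1, a temperature low enough that the β-lithio species neither scrambles nor ring-opens, and carbonyl addition that is faster than exchange with the C–Br bond of 2.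

## Other disconnections considered

Alternative 1: The cut removes the four aryl C–Br bonds (C2–Br and C3–Br of both rings), with the bridge at the ketone level and the C5 oxygens as methyl ethers.
- Forward key step: the symmetric benzophenone A1 is exhaustively brominated (excess Br2, Fe powder, AcOH) to the tetrabromide A2. Carbonyl reduction to CH2 and cleavage of the methyl ethers would then lead to 15.
- In its favour: the skeleton is complete from the start and no ring is built. The directing effects cooperate: the free phenol sends the first bromine ortho to itself (C3) and the methoxy group sends the second para to itself (C2), the pattern expected for 4-hydroxy-3-methoxyaryl carbonyl compounds.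
- Against it here: the second bromine of each ring must enter a site flanked by bromine and the diaryl ketone carbonyl in a ring already deactivated twice, and this must go to completion four times. Foreseeable failure modes are under-bromination to tribromides that are hard to separate from A2, attack at C6, and ipso-attack para to the phenol with cleavage of the ketone. The later reduction of a di-ortho-substituted, electron-poor benzophenone must spare four C–Br bonds, and the demethylation needs BBr3.
- Comparison on structure: both plans deliver every substituent, but A2 owes its regiochemistry to relative rates, whereas in 13 it follows from connectivity.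
- Comparison on mechanism: four successive electrophilic substitutions on a progressively deactivated arene stand against two pericyclic annulations that must beat sulfone self-addition; neither is free of risk.
- Comparison on step economy: Alternative 1 is clearly the better (about three operations from A1 against seven steps). It is also the equal or better in cost of materials and in having no thermally labile intermediate. The chosen plan is ahead only in regiochemical certainty and in avoiding Br2 and BBr3.

Alternative 2: The cut is at C1–C6 and C2–C3 of each ring, so that the bridge carbon with C1 and C2 of both rings comes from the diynone A3 and the C3–C4–C5–C6 unit from the diene A4.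
- Forward key step: A3 takes up two molecules of A4 in a double Diels–Alder reaction to give the bis(cyclohexa-1,4-diene) ketone A5, which would be dehydrogenated to the benzophenone A6.
- In its favour: both rings are built around the future bridge carbon in one operation. The pairing is electronically matched (electron-poor bromoalkynone, electron-rich diene) and should run under milder conditions than step 5, and the symmetric diene poses no regiochemical question.
- Against it here: the cycloaddition installs only the C2 bromine, and C3 arrives as C–H. The C3 bromine would have to be added afterwards at a site between bromine and oxygen, in competition with C6, which brings back the regiochemical problem that a ring-construction strategy is meant to avoid. A3 is a cross-conjugated bis(bromoalkynyl) ketone, to be expected to be a sensitive, hazardous Michael acceptor, and A4 is not a stock chemical. Ketone reduction and fourfold demethylation still follow.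
- Comparison on structure: the chosen plan is better, since 13 carries all four bromines and A5 only two.
- Comparison on mechanism: Alternative 2 is the equal or better. The normal-demand cycloaddition is well matched, and aromatising a cyclohexa-1,4-diene bis(enol ether) is easier than dehydrogenating 13.
- Comparison on step economy: the chosen plan is the equal or better, because A3 and A4 must be prepared and bromination, reduction and deprotection are added after the key step.

Alternative 3: The cut is at C1–C6 and C4–C5 of each ring; C1–C4 of each ring derive from a 2-silyloxyfuran and C5–C6 from an enone. The silyl group is taken as tert-butyldimethylsilyl.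
- Forward key step: the bis(silyloxyfuran) A8, to be made from A7, adds two molecules of the enone A9 (Et2AlCl, then aqueous HCl). The oxa-bridged adducts open and dehydrate to the bis(o-hydroxyacetophenone) A10. A double Dakin oxidation (alkaline H2O2) would convert the acetyl groups into the C5 hydroxyls and give 15.
- In its favour: aromatisation is a redox-neutral dehydration and needs no dehydrogenation. Both bromines and the bridge are placed by construction. Polarity (nucleophilic furan C5 to the enone β-carbon) puts the acetyl group ortho to the new phenol, where a Dakin oxidation can use it.
- Against it here: A8 requires the bridge and then oxidation of each remaining furan α-position to the butenolide level before silylation, with halogen–metal exchange competing on a dibromofuran. The nucleophilic furan terminus is fully substituted, so the first C–C bond creates, twice, a quaternary centre on either side of one CH2. Silyloxyfurans and enones under Lewis acids tend to stop at the conjugate-addition stage instead of closing the ring. The two bromines lower the nucleophilicity, and the final alkaline peroxide step exposes an electron-poor ketone and an oxidisable catechol.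
- Comparison on structure: equal for bromines and bridge, but only one oxygen per ring comes with the cycloaddition, whereas 9 brings both.
- Comparison on mechanism: Alternative 3 is better in its aromatisation mode. The chosen plan is better in using a symmetric two-carbon partner and in not building quaternary centres.
- Comparison on step economy: about equal (roughly eight steps from A7 against seven).

Key step: step 5

Remark on the chemistry: 2 is assumed to be a stock heteroaryl aldehyde, so that the bridge is made by a one-to-one cross-addition.

Remark on the chemistry: 13 and the transient species 10–12 should form as mixtures of diastereomers (endo/exo at the bridged stage; meso and racemic for the pair of cis-fused rings). One isomer is drawn in each case, and all these stereocentres vanish in step 6.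

Remark on handling: the SO2 evolved in step 5 is swept into aqueous NaOH, the dioxirane of step 4 is used only as a cold dilute solution, and DDQ is kept dry and away from acid.

## Route

Step 1
Reactants: 1 3,4-dibromothiophene; 2 4-bromothiophene-3-carbaldehyde
Product: 4 bis(4-bromothiophen-3-yl)methanol, via (4-bromothiophen-3-yl)lithium 3 (not isolated)
Conditions: 1 (1.05 equiv), n-BuLi (1.0 equiv), Et2O, −78 °C; then 2 (1.0 equiv) in Et2O, −78 → 0 °C; H2O
Reagents that add atoms: none
Why: Bromine–lithium exchange on 1 stops at the mono-lithio stage at −78 °C, and in Et2O the β-lithiothiophene 3 should neither isomerise nor ring-open at this temperature. Addition of an aryllithium to an aryl aldehyde is much faster than exchange with the C–Br bond of 2, so one molecule of 3 and one of 2 should combine to the symmetric diarylmethanol 4, and no over-addition is possible at the alkoxide stage.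

Step 2
Reactants: 4 bis(4-bromothiophen-3-yl)methanol
Product: 5 bis(4-bromothiophen-3-yl)methane
Conditions: Et3SiH (3 equiv), CF3CO2H (10 equiv), CH2Cl2, 0 °C → rt, slow addition of 4
Reagents that add atoms: none
Why: Ionic hydrogenation: CF3CO2H ionises the carbinol to a di(3-thienyl)methyl cation, which Et3SiH reduces by hydride transfer; the metal-free conditions leave both C–Br bonds intact, and slow addition of 4 to the silane/acid mixture keeps Friedel–Crafts self-alkylation at the free thiophene α-positions down.

Step 3
Reactants: 5 bis(4-bromothiophen-3-yl)methane
Product: 7 bis(4,5-dibromothiophen-3-yl)methane, via bis(4-bromo-5-lithiothiophen-3-yl)methane 6 (not isolated)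
Conditions: LiN(i-Pr)2 (2.2 equiv), THF, −78 °C; BrCl2CCCl2Br (2.4 equiv), −78 °C → rt
Reagents that add atoms: 1,2-dibromo-1,1,2,2-tetrachloroethane, BrC(Cl)(Cl)C(Cl)(Cl)Br
Why: Deprotonative lithiation: the ring hydrogen between sulfur and the C–Br carbon is the most acidic C–H of each ring, and the 2-lithio-3-bromothiophene arrangement in 6 is the thermodynamically preferred one, so no halogen dance is expected; the dibromotetrachloroethane transfers electrophilic bromine with loss of tetrachloroethene. At −78 °C the hindered amide should remove the sp2 ring hydrogen much faster than a hydrogen of the bridge CH2.

Step 4
Reactants: 7 bis(4,5-dibromothiophen-3-yl)methane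
Product: 8 3,3'-methylenebis(4,5-dibromothiophene 1,1-dioxide)
Conditions: dimethyldioxirane (ca. 0.07 M in acetone, 6 equiv), CH2Cl2, 0 °C → rt, dark; evaporation below 25 °C, used at once
Reagents that add atoms: dimethyldioxirane, CC1(C)OO1
Why: Electrophilic oxygen transfer from a dioxirane to thiophene sulfur, the second transfer to each sulfur being faster than the first, is an established way to thiophene 1,1-dioxides, including halogenated and thermally labile ones; the conditions are neutral and the only by-product is acetone, so 8 should be obtained by cold evaporation before its rings can add to each other.

Step 5
Reactants: 8 3,3'-methylenebis(4,5-dibromothiophene 1,1-dioxide); 9 vinylene carbonate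
Product: 13 bis(6,7-dibromo-2-oxo-cis-3a,7a-dihydro-1,3-benzodioxol-5-yl)methane, via sulfur dioxide-bridged monoadduct 10 (not isolated), via half-annulated monosulfone 11 (not isolated), via sulfur dioxide-bridged second adduct 12 (not isolated)
Conditions: 9 (neat, ca. 30 equiv), BHT (1 mol%), 100–110 °C, Ar sweep (SO2 into aq. NaOH), 8 added in portions; excess 9 distilled off under vacuum below 50 °C; crude 13 taken directly into step 6
Reagents that add atoms: vinylene carbonate (second molecule of 9), O=C1OC=CO1
Why: Each sulfone ring of 8 is an electron-poor, non-aromatic cyclic diene (LUMO lowered by the sulfonyl group and two bromines) that takes up one molecule of the enediol carbonate 9 in an inverse-demand [4+2] cycloaddition across its two α-carbons, giving a 7-thiabicyclo[2.2.1]hept-2-ene 7,7-dioxide (10, later 12). This strained bridged sulfone then loses SO2 by a thermally allowed cheletropic extrusion, leaving a cyclohexa-1,3-diene (11, then 13), so that one molecule of 8 consumes two molecules of 9 and releases two of SO2. The closest known reaction type is the annulation of tetrahalothiophene 1,1-dioxides with alkenes, together with the use of 9 as a two-carbon enediol partner toward electron-poor dienes such as cyclopentadienones and 2-pyrones. Each of the two six-membered rings is closed by [4+2] cycloaddition, four carbons from the sulfone and two from 9, with C3–C4 and C5–C6 (target numbering) as the new bonds. The two stereocentres of each ring (C3a and C7a) are cis because 9 is a cis-alkene locked in a five-membered ring and adds suprafacially; endo versus exo approach and the relation between the two rings only decide which diastereomers form, and all four centres are erased in step 6. No regioselectivity is needed, since 9 is symmetric. The selectivity that matters is chemoselectivity: cross-cycloaddition must beat self-addition of the sulfone rings and further reaction or carbonate elimination of the diene product. The bromine at one diene terminus and the substituents at both β-carbons slow self-addition sterically, and 9 as solvent in large excess, portionwise addition of 8, the lowest temperature that sustains SO2 evolution and a radical inhibitor against polymerisation of 9 should secure the rest.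

Step 6
Reactants: 13 bis(6,7-dibromo-2-oxo-cis-3a,7a-dihydro-1,3-benzodioxol-5-yl)methane
Product: 14 bis(6,7-dibromo-2-oxo-1,3-benzodioxol-5-yl)methane
Conditions: DDQ (2.4 equiv), PhCl (dry), 60–80 °C, Ar
Reagents that add atoms: none
Why: DDQ dehydrogenation of a cyclohexa-1,3-diene: hydride abstraction from the allylic, oxygen-bearing C3a–H gives a pentadienyl (arenium-type) cation that loses the C7a proton, and the gain of aromaticity drives both rings to the arene; in dry, non-polar PhCl, ionisation of the allylic C–O bond, which would lead to a phenol, is disfavoured. The carbonates, all C–Br bonds and the bridge CH2, which ends up between two electron-poor arenes, are inert to the quinone.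

Step 7
Reactants: 14 bis(6,7-dibromo-2-oxo-1,3-benzodioxol-5-yl)methane
Product: 15 bis(2,3-dibromo-4,5-dihydroxyphenyl)methane
Conditions: NaHCO3 (0.2 equiv), THF/H2O 3:1 (degassed), rt → 40 °C, Ar; dilute HCl on work-up
Reagents that add atoms: none
Why: Cyclic aryl carbonates are activated esters: water or hydroxide adds to the carbonyl, a phenoxide leaves and the resulting aryl hydrogen carbonate decarboxylates, so both catechols should be released with loss of CO2 under very mild conditions; exclusion of air and an acidic work-up guard against oxidation of the catechols to o-quinones, and no C–Br bond is affected.

## Compound list

1 | 3,4-dibromothiophene | Brc1cscc1Br | starting material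
2 | 4-bromothiophene-3-carbaldehyde | O=Cc1cscc1Br | starting material
3 | (4-bromothiophen-3-yl)lithium (not isolated) | [Li]c1cscc1Br | intermediate
4 | bis(4-bromothiophen-3-yl)methanol | OC(c1cscc1Br)c1cscc1Br | intermediate
5 | bis(4-bromothiophen-3-yl)methane | Brc1cscc1Cc1cscc1Br | intermediate
6 | bis(4-bromo-5-lithiothiophen-3-yl)methane (not isolated) | [Li]c1scc(Cc2csc([Li])c2Br)c1Br | intermediate
7 | bis(4,5-dibromothiophen-3-yl)methane | Brc1scc(Cc2csc(Br)c2Br)c1Br | intermediate
8 | 3,3'-methylenebis(4,5-dibromothiophene 1,1-dioxide) | O=S1(=O)C=C(CC2=CS(=O)(=O)C(Br)=C2Br)C(Br)=C1Br | intermediate
9 | vinylene carbonate (1,3-dioxol-2-one) | O=C1OC=CO1 | starting material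
10 | monoadduct (not isolated): one ring as the carbonate-fused 7-thiabicyclo[2.2.1]hept-2-ene 7,7-dioxide (endo drawn), the other still a thiophene 1,1-dioxide | C(C1=C(Br)[C@]2(Br)[C@@H]3OC(=O)O[C@@H]3[C@H]1S2(=O)=O)C1=CS(=O)(=O)C(Br)=C1Br | intermediate
11 | half-annulated compound (not isolated): one cis-3a,7a-dihydrocatechol carbonate ring, one thiophene 1,1-dioxide ring | C(C1=C[C@H]2OC(=O)O[C@H]2C(Br)=C1Br)C1=CS(=O)(=O)C(Br)=C1Br | intermediate
12 | second adduct (not isolated): one cis-3a,7a-dihydrocatechol carbonate ring, one carbonate-fused 7-thiabicyclo[2.2.1]hept-2-ene 7,7-dioxide ring (endo drawn) | C(C1=C[C@H]2OC(=O)O[C@H]2C(Br)=C1Br)C1=C(Br)[C@]2(Br)[C@@H]3OC(=O)O[C@@H]3[C@H]1S2(=O)=O | intermediate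
13 | bis(6,7-dibromo-2-oxo-cis-3a,7a-dihydro-1,3-benzodioxol-5-yl)methane (cis ring fusions; one diastereomer drawn) | C(C1=C[C@H]2OC(=O)O[C@H]2C(Br)=C1Br)C1=C[C@H]2OC(=O)O[C@H]2C(Br)=C1Br | intermediate
14 | bis(6,7-dibromo-2-oxo-1,3-benzodioxol-5-yl)methane | O=C1Oc2cc(Cc3cc4OC(=O)Oc4c(Br)c3Br)c(Br)c(Br)c2O1 | intermediate
15 | bis(2,3-dibromo-4,5-dihydroxyphenyl)methane | Oc1cc(Cc2cc(O)c(O)c(Br)c2Br)c(Br)c(Br)c1O | target

## Step count and least certain steps

Total step count: 7. Longest linear sequence: 7 steps (1 to 15). The route is linear and, from 4 onwards, two-directional, with 2 and 9 as the only other inputs.

Step 5 (key step). The most likely failure is consumption of the sulfone rings by self-cycloaddition, one ring acting as diene and the C2=C3 bond of another as the two-carbon partner, faster than capture by 9. This is plausible because 9 is only a moderately electron-rich partner and 8 is less activated than a tetrahalothiophene dioxide. A second risk is thermal loss of the carbonate from the diene rings at the temperature required. The fallback sets out from 8 and comes back at 15; it exchanges the carbonate for a much more electron-rich enediol acetal, so the cycloaddition can run near room temperature and the oxygen substituents become poor leaving groups. Compound 8 is treated with 2,2-dimethyl-1,3-dioxole (a known, volatile enediol acetonide, used in excess) in CH2Cl2 at rt to 40 °C. Cycloaddition and SO2 loss should give bis(6,7-dibromo-2,2-dimethyl-cis-3a,7a-dihydro-1,3-benzodioxol-5-yl)methane F1. DDQ dehydrogenation then gives bis(6,7-dibromo-2,2-dimethyl-1,3-benzodioxol-5-yl)methane F2, and warm aqueous CF3CO2H cleaves both aryl acetonides to give 15.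

Step 4. The most likely failure is incomplete oxygen transfer to the bromine-deactivated sulfur atoms, together with loss of partly or fully oxidised rings through cycloaddition with each other during a long reaction or on concentration. The fallback sets out from 5 and comes back at 8; it passes through a silyl-substituted sulfone that is easier to make and to handle. Compound 5 is lithiated as in step 3 and quenched with Me3SiCl to give bis[4-bromo-5-(trimethylsilyl)thiophen-3-yl]methane F3. α-Silylthiophenes are known to be oxidised cleanly by mCPBA (CH2Cl2, rt) and their dioxides are robust, which should give 3,3'-methylenebis[4-bromo-5-(trimethylsilyl)thiophene 1,1-dioxide] F4. Ipso-bromodesilylation with Br2/AgBF4 in CH2Cl2 at 0 °C then delivers 8.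

Step 6. The most likely failure is ionisation or thermal elimination of the allylic carbonate C–O bond, with loss of CO2, overtaking the slow hydride abstraction from an electron-poor diene; this would lead to ring-deoxygenated phenols. The fallback sets out from 13 and comes back at 15, bypassing 14; it changes the aromatisation from C–H hydride abstraction to carbinol oxidation. Methanolysis of 13 (catalytic K2CO3, MeOH, 0 °C) gives bis(5,6-dibromo-cis-3,4-dihydroxycyclohexa-1,5-dien-1-yl)methane F5. Swern oxidation (DMSO, (COCl)2, Et3N, −78 °C) of one allylic carbinol per ring gives a 6-hydroxycyclohexa-2,4-dienone that tautomerises to the catechol. A Na2S2O4 wash returns any o-quinone formed by over-oxidation, giving 15 directly.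

Step 3. The most likely failure is competing deprotonation of the bridge CH2, which is activated by two heteroaryl groups, or incomplete lithiation of the second ring; either would give mixtures of bromination patterns that are hard to separate. The fallback sets out from 4 and comes back at 7; it brominates before deoxygenation, so that the bridge carbon is protected as its lithium alkoxide. Compound 4 is treated with LiN(i-Pr)2 (3.3 equiv, THF, −78 °C) and the same bromine donor to give bis(4,5-dibromothiophen-3-yl)methanol F6. Et3SiH/CF3CO2H then reduces F6 to 7.

## Further compounds

F1 | step 5 | bis(6,7-dibromo-2,2-dimethyl-cis-3a,7a-dihydro-1,3-benzodioxol-5-yl)methane | C(C1=C[C@H]2OC(C)(C)O[C@H]2C(Br)=C1Br)C1=C[C@H]2OC(C)(C)O[C@H]2C(Br)=C1Br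
F2 | step 5 | bis(6,7-dibromo-2,2-dimethyl-1,3-benzodioxol-5-yl)methane | CC1(C)Oc2cc(Cc3cc4OC(C)(C)Oc4c(Br)c3Br)c(Br)c(Br)c2O1
F3 | step 4 | bis[4-bromo-5-(trimethylsilyl)thiophen-3-yl]methane | C[Si](C)(C)c1scc(Cc2csc([Si](C)(C)C)c2Br)c1Br
F4 | step 4 | 3,3'-methylenebis[4-bromo-5-(trimethylsilyl)thiophene 1,1-dioxide] | O=S1(=O)C=C(CC2=CS(=O)(=O)C([Si](C)(C)C)=C2Br)C(Br)=C1[Si](C)(C)C
F5 | step 6 | bis(5,6-dibromo-cis-3,4-dihydroxycyclohexa-1,5-dien-1-yl)methane | C(C1=C[C@@H](O)[C@@H](O)C(Br)=C1Br)C1=C[C@@H](O)[C@@H](O)C(Br)=C1Br
F6 | step 3 | bis(4,5-dibromothiophen-3-yl)methanol | OC(c1csc(Br)c1Br)c1csc(Br)c1Br
A1 | alternative 1 | bis(4-hydroxy-3-methoxyphenyl)methanone | COc1cc(C(=O)c2ccc(O)c(OC)c2)ccc1O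
A2 | alternative 1 | bis(2,3-dibromo-4-hydroxy-5-methoxyphenyl)methanone | COc1cc(C(=O)c2cc(OC)c(O)c(Br)c2Br)c(Br)c(Br)c1O
A3 | alternative 2 | 1,5-dibromopenta-1,4-diyn-3-one | O=C(C#CBr)C#CBr
A4 | alternative 2 | 2,3-dimethoxybuta-1,3-diene | COC(=C)C(=C)OC
A5 | alternative 2 | bis(2-bromo-4,5-dimethoxycyclohexa-1,4-dien-1-yl)methanone | O=C(C1=C(Br)CC(OC)=C(OC)C1)C1=C(Br)CC(OC)=C(OC)C1
A6 | alternative 2 | bis(2-bromo-4,5-dimethoxyphenyl)methanone | COc1cc(Br)c(C(=O)c2cc(OC)c(OC)cc2Br)cc1OC
A7 | alternative 3 | 3,4-dibromofuran | Brc1cocc1Br
A8 | alternative 3 | bis[3,4-dibromo-5-(tert-butyldimethylsilyloxy)furan-2-yl]methane | CC(C)(C)[Si](C)(C)Oc1oc(Cc2oc(O[Si](C)(C)C(C)(C)C)c(Br)c2Br)c(Br)c1Br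
A9 | alternative 3 | methyl vinyl ketone | CC(=O)C=C
A10 | alternative 3 | bis(5-acetyl-2,3-dibromo-4-hydroxyphenyl)methane | CC(=O)c1cc(Cc2cc(C(C)=O)c(O)c(Br)c2Br)c(Br)c(Br)c1O
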